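The route rests on one disconnection of ring A (C1–C5, C10; drimane numbering): the para-related bonds C3–C4 and C5–C10 are the two σ-bonds of an intramolecular Diels–Alder reaction. The feature exploited is that C3 carries oxygen (carried as boron on a diene terminus), C4 is the gem-dimethyl terminus of an enone, and C6, sp2 in the target, can be the activating ketone of a C6–C9 tether, so the same event closes ring B. An acyclic trienone controlled by the single C9 stereocentre and a (Z)-configured dienylboronate thus gives both rings, both quaternary carbons and C3, C5 and C10 in one operation.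

Key step: step 10

Remark (numbering, abbreviations): C1–C12 are drimane locants of the target (ring A = C1–C5 and C10; ring B = C5–C10; C11 = CH2O on C9; C12 = exocyclic CH2 on C8); Bpin = 4,4,5,5-tetramethyl-1,3,2-dioxaborolan-2-yl; TBS = tert-butyldimethylsilyl; Bn = benzyl.
Remark (assumption): the aldol of step 9 is drawn as its Felkin–Anh epimer (8S); C8 becomes sp2 in step 16, so a minor 8R epimer would converge on the same compound 26.

Step 1
Reactants: 1 (S)-4-benzyloxazolidin-2-one; 2 3-methylbut-2-enoyl chloride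
Product: 3 (S)-4-benzyl-3-(3-methylbut-2-enoyl)oxazolidin-2-one
Conditions: n-BuLi, THF, −78 °C; then 2, −78 → 0 °C
Reagents that add atoms: none
Why: N-acylation of the lithiated oxazolidinone by the acid chloride is the standard imide formation and creates no stereocentre.

Step 2
Reactants: 3 imide; 4 benzyl chloromethyl ether
Product: 5 (S)-4-benzyl-3-[(R)-2-(benzyloxymethyl)-3-methylbut-3-enoyl]oxazolidin-2-one
Conditions: NaN(SiMe3)2, THF, −78 °C; then 4, −78 → −40 °C
Reagents that add atoms: none
Why: Evans alkylation: γ-deprotonation gives the chelated sodium (Z)-dienolate, which should be alkylated at the α-carbon on the face opposite the benzyl group, setting C9 (R here) and leaving the isopropenyl group (C10, its methyl, C1) deconjugated.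

Step 3
Reactants: 5 alkylated imide
Product: 6 (S)-2-(benzyloxymethyl)-3-methylbut-3-en-1-ol
Conditions: LiBH4, MeOH (1 equiv), Et2O, 0 °C
Reagents that add atoms: none
Why: Reductive cleavage of the imide by borohydride gives the primary alcohol (future C8) without touching C9 and returns the auxiliary.

Step 4
Reactants: 6 alcohol; 7 acryloyl chloride
Product: 8 (R)-2-(benzyloxymethyl)-3-methylbut-3-en-1-yl prop-2-enoate
Conditions: Et3N, CH2Cl2, 0 °C
Reagents that add atoms: none
Why: Simple O-acylation installs the temporary acrylate tether that brings in C2.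

Step 5
Reactants: 8 acrylate
Product: 9 (R)-5-(benzyloxymethyl)-4-methyl-5,6-dihydro-2H-pyran-2-one
Conditions: second-generation Grubbs catalyst (5 mol %), PhMe (5 mM), 80 °C
Reagents that add atoms: none
Why: Ring-closing metathesis of the acrylate with the isopropenyl group should form the trisubstituted C1=C10 alkene, and the six-membered ring fixes it as Z (C9 cis to C2).

Step 6
Reactants: 9 lactone
Product: 10 (5R)-5-(benzyloxymethyl)-4-methyl-5,6-dihydro-2H-pyran-2-ol (both anomers)
Conditions: i-Bu2AlH (1.1 equiv), CH2Cl2, −78 °C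
Reagents that add atoms: none
Why: Partial 1,2-reduction of the unsaturated lactone stops at the aluminium hemiacetal at low temperature and gives the lactol, a masked (Z)-enal.

Step 7
Reactants: 10 lactol; 11 2-(dichloromethyl)-4,4,5,5-tetramethyl-1,3,2-dioxaborolane
Product: 12 (2S,3Z,5E)-2-(benzyloxymethyl)-3-methyl-6-Bpin-hexa-3,5-dien-1-ol
Conditions: CrCl2 (8 equiv), LiI (4 equiv), THF, 25 °C
Reagents that add atoms: none
Why: Takai–Utimoto boryl olefination: the lactol reacts through its open (Z)-hydroxy enal and the geminal dichromium reagent should give the (E)-alkenylboronate, so the (1E,3Z)-diene is complete and the C8 hydroxyl is released.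

Step 8
Reactants: 12 dienyl boronate alcohol
Product: 13 (2R,3Z,5E)-2-(benzyloxymethyl)-3-methyl-6-Bpin-hexa-3,5-dienal
Conditions: Dess–Martin periodinane, pyridine, CH2Cl2, 0 °C; used crude
Reagents that add atoms: none
Why: Dess–Martin oxidation under buffered, non-basic conditions should give the aldehyde (C8) without epimerising the adjacent C9 centre or moving the diene.

Step 9
Reactants: 13 aldehyde; 14 4-methylpent-3-en-2-one (mesityl oxide)
Product: 16 (6S,7R,8Z,10E)-7-(benzyloxymethyl)-6-(tert-butyldimethylsilyloxy)-2,8-dimethyl-11-Bpin-undeca-2,8,10-trien-4-one, via lithium aldolate 15 (not isolated)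
Conditions: LiN(i-Pr)2, 14, THF, −78 °C; then 13; then TBSOTf, −78 → −40 °C
Reagents that add atoms: tert-butyldimethylsilyl trifluoromethanesulfonate CC(C)(C)[Si](C)(C)OS(=O)(=O)C(F)(F)F
Why: Aldol addition of the kinetic (methyl-side) lithium enolate of mesityl oxide to the aldehyde forms C7–C8 (Felkin–Anh addition anti to the dienyl group should favour 8S, a centre that is erased later) and the aldolate is silylated in the same flask to block retro-aldol cleavage.

Step 10
Reactants: 16 trienone
Product: 18 trans-fused decalone (3R,5R,8S,9R,10S)-11-benzyloxy-3-Bpin-8-(TBS-oxy)-12-nordrim-1-en-6-one, via cis-fused cycloadduct 17 (not isolated)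
Conditions: PhMe (5 mM), BHT, 160 °C, sealed tube; then DBU, 80 °C
Reagents that add atoms: none
Why: Thermal intramolecular Diels–Alder reaction (closest known types: cyclisation of 1,7,9-decatrien-3-ones and cycloadditions of 1-boryl dienes): the (1E,3Z)-dienylboronate C3=C2–C1=C10 adds suprafacially across the enone C4=C5 and forms C3–C4 and C5–C10 in one concerted, asynchronous [4+2] event. Ring A closes as the new cyclohexene that contains both new bonds, and ring B closes at the same time in the fused mode through the four-atom tether C6–C7–C8–C9, with C5–C10 as its last bond. C10 is set by C9: in the Z-diene 1,3-allylic strain holds H9 in the diene plane towards C2, so the tether (C8) and the CH2OBn group lie on opposite faces and C5 can only bond to the face that carries C8, which puts C11 cis to the new angular methyl. C3 follows from the diene geometry, the outside boryl group and the outside methyl on C10 ending cis on ring A, so that later oxidation with retention gives the required carbinol; C4 is not stereogenic. The tether on the inside position of the diene forces the C6 carbonyl exo and gives the cis-fused ketone 17, whose C5 (alpha to the ketone) is then equilibrated by DBU to the trans-fused ketone 18, in which the silyloxy and CH2OBn groups are both equatorial. The step needs the fused regiochemistry, which the short tether enforces (the bridged mode would need an eight-membered ring), and it needs the cycloaddition to outrun a 1,5-hydrogen shift of the Z-diene, which the ketone-activated dienophile next to the tether should secure.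

Step 11
Reactants: 18 trans-fused decalone
Product: 19 (3R,5R,8S,9R,10S)-11-hydroxy-3-Bpin-8-(TBS-oxy)-12-nordriman-6-one
Conditions: H2 (3 bar), Pd/C, EtOAc, 25 °C
Reagents that add atoms: none
Why: Heterogeneous hydrogenation should saturate the only C=C bond (C1=C2) and hydrogenolyse the benzyl ether in the same operation, the boronate, ketone and silyl ether being inert.

Step 12
Reactants: 19 hydroxy ketone; 20 7-hydroxy-2H-chromen-2-one (umbelliferone)
Product: 21 (3R,5R,8S,9R,10S)-11-(2-oxo-2H-chromen-7-yloxy)-3-Bpin-8-(TBS-oxy)-12-nordriman-6-one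
Conditions: PPh3, DIAD, THF, 0 → 40 °C
Reagents that add atoms: none
Why: Mitsunobu etherification of the primary C11 alcohol with the acidic phenol forms the aryl ether by SN2 at CH2 and touches no stereocentre.

Step 13
Reactants: 21 aryl ether ketone
Product: 22 (3R,5R,8R,9R,10S)-11-(2-oxo-2H-chromen-7-yloxy)-3-Bpin-8-(TBS-oxy)-12-nordrim-6-en-6-yl trifluoromethanesulfonate
Conditions: KN(SiMe3)2, THF, −78 °C; then N-(5-chloropyridin-2-yl)bis(trifluoromethanesulfonimide), −78 °C
Reagents that add atoms: N-(5-chloropyridin-2-yl)bis(trifluoromethanesulfonimide) O=S(=O)(N(c1ccc(Cl)cn1)S(=O)(=O)C(F)(F)F)C(F)(F)F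
Why: Kinetic enolisation should occur at the C7 methylene (C5 is tertiary and flanked by two quaternary carbons) and O-sulfonylation of the potassium enolate gives the C6=C7 enol triflate before the equatorial silyloxy group can be eliminated.

Step 14
Reactants: 22 enol triflate
Product: 23 (3R,5R,8S,9R,10R)-11-(2-oxo-2H-chromen-7-yloxy)-3-Bpin-8-(TBS-oxy)-12-nordrim-6-ene
Conditions: Pd(OAc)2 (5 mol %), PPh3, Bu3N, HCO2H, DMF, 60 °C
Reagents that add atoms: none
Why: Palladium-catalysed formate reduction of the enol triflate (oxidative addition to zerovalent palladium, hydride transfer from formate, reductive elimination) should give the C6=C7 alkene and leave the alkylboronate and the lactone untouched.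

Step 15
Reactants: 23 alkene
Product: 25 (3R,5S,8S,9R,10R)-11-(2-oxo-2H-chromen-7-yloxy)-12-nordrim-6-ene-3,8-diol, via allylic alcohol boronate 24 (not isolated)
Conditions: Bu4NF, THF, 25 °C; then NaBO3·4H2O, H2O, 40 °C
Reagents that add atoms: sodium perborate [Na+].OB(O)O[O-]
Why: Fluoride desilylation frees the C8 alcohol and perborate oxidation of the C–B bond proceeds by 1,2-migration with retention, so the C3 carbinol keeps the configuration set in the cycloaddition.

Step 16
Reactants: 25 diol
Product: 26 (3R,5S,9R,10R)-3-hydroxy-11-(2-oxo-2H-chromen-7-yloxy)-12-nordrim-6-en-8-one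
Conditions: MnO2, CH2Cl2, 25 °C
Reagents that add atoms: none
Why: Manganese dioxide oxidises only the allylic C8 alcohol, which gives the C6=C7–C8=O enone under neutral conditions and erases the C8 centre while the saturated C3 alcohol remains.

Step 17
Reactants: 26 enone
Product: 27 target, 7-{[(1R,4aS,6R,8aR)-6-hydroxy-5,5,8a-trimethyl-2-methylidene-1,2,4a,5,6,7,8,8a-octahydronaphthalen-1-yl]methoxy}-2H-chromen-2-one
Conditions: Zn, CH2Br2, TiCl4, THF–CH2Cl2, 0 → 25 °C
Reagents that add atoms: dibromomethane BrCBr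
Why: Lombardo–Takai methylenation with the non-basic zinc–titanium methylene reagent should convert the ketone into the exocyclic C8=C12 alkene without epimerising C9, eliminating the β-aryloxy group or attacking the lactone.

Compound list
1 | (S)-4-benzyloxazolidin-2-one | O=C1N[C@@H](Cc2ccccc2)CO1 | starting material
2 | 3-methylbut-2-enoyl chloride | CC(C)=CC(=O)Cl | starting material
3 | (S)-4-benzyl-3-(3-methylbut-2-enoyl)oxazolidin-2-one | CC(C)=CC(=O)N1C(=O)OC[C@@H]1Cc1ccccc1 | intermediate
4 | benzyl chloromethyl ether | ClCOCc1ccccc1 | starting material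
5 | (S)-4-benzyl-3-[(R)-2-(benzyloxymethyl)-3-methylbut-3-enoyl]oxazolidin-2-one | C=C(C)[C@@H](C(=O)N1C(=O)OC[C@@H]1Cc1ccccc1)COCc1ccccc1 | intermediate
6 | (S)-2-(benzyloxymethyl)-3-methylbut-3-en-1-ol | C=C(C)[C@@H](CO)COCc1ccccc1 | intermediate
7 | acryloyl chloride | C=CC(=O)Cl | starting material
8 | (R)-2-(benzyloxymethyl)-3-methylbut-3-en-1-yl prop-2-enoate | C=C(C)[C@@H](COC(=O)C=C)COCc1ccccc1 | intermediate
9 | (R)-5-(benzyloxymethyl)-4-methyl-5,6-dihydro-2H-pyran-2-one | O=C1C=C(C)[C@@H](CO1)COCc1ccccc1 | intermediate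
10 | (5R)-5-(benzyloxymethyl)-4-methyl-5,6-dihydro-2H-pyran-2-ol (both anomers) | OC1C=C(C)[C@@H](CO1)COCc1ccccc1 | intermediate
11 | 2-(dichloromethyl)-4,4,5,5-tetramethyl-1,3,2-dioxaborolane | ClC(Cl)B1OC(C)(C)C(C)(C)O1 | starting material
12 | (2S,3Z,5E)-2-(benzyloxymethyl)-3-methyl-6-Bpin-hexa-3,5-dien-1-ol | CC1(C)OB(/C=C/C=C(C)\[C@@H](CO)COCc2ccccc2)OC1(C)C | intermediate
13 | (2R,3Z,5E)-2-(benzyloxymethyl)-3-methyl-6-Bpin-hexa-3,5-dienal | CC1(C)OB(/C=C/C=C(C)\[C@@H](C=O)COCc2ccccc2)OC1(C)C | intermediate
14 | 4-methylpent-3-en-2-one (mesityl oxide) | CC(=O)C=C(C)C | starting material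
15 | (6S,7R,8Z,10E)-7-(benzyloxymethyl)-6-hydroxy-2,8-dimethyl-11-Bpin-undeca-2,8,10-trien-4-one (present as its lithium alkoxide) | CC1(C)OB(/C=C/C=C(C)\[C@@H]([C@H](CC(=O)C=C(C)C)O)COCc2ccccc2)OC1(C)C | intermediate
16 | (6S,7R,8Z,10E)-7-(benzyloxymethyl)-6-(tert-butyldimethylsilyloxy)-2,8-dimethyl-11-Bpin-undeca-2,8,10-trien-4-one | CC1(C)OB(/C=C/C=C(C)\[C@@H]([C@H](CC(=O)C=C(C)C)O[Si](C)(C)C(C)(C)C)COCc2ccccc2)OC1(C)C | intermediate
17 | cis-fused cycloadduct, (3R,5S,8S,9R,10S)-11-benzyloxy-3-Bpin-8-(TBS-oxy)-12-nordrim-1-en-6-one | CC(C)(C)[Si](C)(C)O[C@H]1CC(=O)[C@H]2C(C)(C)[C@H](B3OC(C)(C)C(C)(C)O3)C=C[C@@]2(C)[C@@H]1COCc1ccccc1 | intermediate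
18 | trans-fused decalone, (3R,5R,8S,9R,10S)-11-benzyloxy-3-Bpin-8-(TBS-oxy)-12-nordrim-1-en-6-one | CC(C)(C)[Si](C)(C)O[C@H]1CC(=O)[C@@H]2C(C)(C)[C@H](B3OC(C)(C)C(C)(C)O3)C=C[C@@]2(C)[C@@H]1COCc1ccccc1 | intermediate
19 | (3R,5R,8S,9R,10S)-11-hydroxy-3-Bpin-8-(TBS-oxy)-12-nordriman-6-one | CC(C)(C)[Si](C)(C)O[C@H]1CC(=O)[C@@H]2C(C)(C)[C@H](B3OC(C)(C)C(C)(C)O3)CC[C@@]2(C)[C@@H]1CO | intermediate
20 | 7-hydroxy-2H-chromen-2-one (umbelliferone) | O=c1ccc2ccc(O)cc2o1 | starting material
21 | (3R,5R,8S,9R,10S)-11-(2-oxo-2H-chromen-7-yloxy)-3-Bpin-8-(TBS-oxy)-12-nordriman-6-one | CC(C)(C)[Si](C)(C)O[C@H]1CC(=O)[C@@H]2C(C)(C)[C@H](B3OC(C)(C)C(C)(C)O3)CC[C@@]2(C)[C@@H]1COc1ccc2ccc(=O)oc2c1 | intermediate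
22 | (3R,5R,8R,9R,10S)-11-(2-oxo-2H-chromen-7-yloxy)-3-Bpin-8-(TBS-oxy)-12-nordrim-6-en-6-yl trifluoromethanesulfonate | CC(C)(C)[Si](C)(C)O[C@H]1C=C(OS(=O)(=O)C(F)(F)F)[C@@H]2C(C)(C)[C@H](B3OC(C)(C)C(C)(C)O3)CC[C@@]2(C)[C@@H]1COc1ccc2ccc(=O)oc2c1 | intermediate
23 | (3R,5R,8S,9R,10R)-11-(2-oxo-2H-chromen-7-yloxy)-3-Bpin-8-(TBS-oxy)-12-nordrim-6-ene | CC(C)(C)[Si](C)(C)O[C@H]1C=C[C@@H]2C(C)(C)[C@H](B3OC(C)(C)C(C)(C)O3)CC[C@@]2(C)[C@@H]1COc1ccc2ccc(=O)oc2c1 | intermediate
24 | (3R,5R,8S,9R,10R)-11-(2-oxo-2H-chromen-7-yloxy)-3-Bpin-12-nordrim-6-en-8-ol | O[C@H]1C=C[C@@H]2C(C)(C)[C@H](B3OC(C)(C)C(C)(C)O3)CC[C@@]2(C)[C@@H]1COc1ccc2ccc(=O)oc2c1 | intermediate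
25 | (3R,5S,8S,9R,10R)-11-(2-oxo-2H-chromen-7-yloxy)-12-nordrim-6-ene-3,8-diol | O[C@H]1C=C[C@@H]2C(C)(C)[C@H](O)CC[C@@]2(C)[C@@H]1COc1ccc2ccc(=O)oc2c1 | intermediate
26 | (3R,5S,9R,10R)-3-hydroxy-11-(2-oxo-2H-chromen-7-yloxy)-12-nordrim-6-en-8-one | O=C1C=C[C@@H]2C(C)(C)[C@H](O)CC[C@@]2(C)[C@@H]1COc1ccc2ccc(=O)oc2c1 | intermediate
27 | 7-{[(1R,4aS,6R,8aR)-6-hydroxy-5,5,8a-trimethyl-2-methylidene-1,2,4a,5,6,7,8,8a-octahydronaphthalen-1-yl]methoxy}-2H-chromen-2-one | C=C1C=C[C@@H]2C(C)(C)[C@H](O)CC[C@@]2(C)[C@@H]1COc1ccc2ccc(=O)oc2c1 | target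

Total step count: 17. Longest linear sequence: 17 steps (1 → 27); the route is fully linear.

Steps most likely to fail, each with a fallback:

Step 10 (key step). The cycloaddition may be too slow because a Z-configured diene terminus must bond to a β,β-disubstituted enone, so that the 1,5-hydrogen shift of the diene or thermal decomposition wins; the base equilibration at the hindered C5 may also stay incomplete. The fallback sets out from 13 and comes back at 18. Aldehyde 13 is treated with the lithium enolate of pent-3-yn-2-one and the aldolate is silylated as in step 9, which should give the ynone silyl ether F1. Its intramolecular Diels–Alder reaction uses a slimmer and more reactive alkyne dienophile, with the same control of C10 and C3 and no ring-fusion question, and should give the bicyclic dienone F2. Conjugate addition of Me2CuLi (Me3SiCl, THF, −78 °C) to C4 completes the gem-dimethyl group, and protonation of the C5 enolate anti to the angular methyl (with DBU equilibration if needed) gives 18.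

Step 7. The lactol may open too slowly for the chromium reagent, or the liberated (Z)-enal may isomerise to the E isomer before it is olefinated, which would lose the diene geometry on which step 10 depends. The fallback sets out from 10 and comes back at 12. Seyferth–Gilbert homologation of the lactol with dimethyl (1-diazo-2-oxopropyl)phosphonate (K2CO3, MeOH, 0 °C) should give the (Z)-enyne alcohol F3. Syn-hydroboration of its terminal alkyne with pinacolborane (cat. Cp2Zr(H)Cl, Et3N, 60 °C; O-boryl group hydrolysed on work-up) then gives the (E)-alkenylboronate 12.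

Step 17. During methylenation the β-aryloxy enone may lose umbelliferone by β-elimination or epimerise at C9, or the hindered carbonyl may react too slowly, so that the lactone is attacked instead. The fallback sets out from 26 and comes back at 27. Chemoselective 1,2-addition of Me3SiCH2Li/CeCl3 (THF, −78 °C) to the ketone should give the β-hydroxysilane F4, and acid-promoted Peterson elimination (HF·pyridine, MeCN, 0 °C) then gives the exocyclic alkene 27 without any basic step.

Further compounds
F1 | step 10 | (6S,7R,8Z,10E)-7-(benzyloxymethyl)-6-(tert-butyldimethylsilyloxy)-8-methyl-11-Bpin-undeca-8,10-dien-2-yn-4-one | CC1(C)OB(/C=C/C=C(C)\[C@@H]([C@H](CC(=O)C#CC)O[Si](C)(C)C(C)(C)C)COCc2ccccc2)OC1(C)C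
F2 | step 10 | bicyclic dienone, 11-benzyloxy-3-Bpin-8-(TBS-oxy)-4-methyl-12,13-dinordrima-1,4-dien-6-one (C3, C8, C9, C10 as in 18) | CC(C)(C)[Si](C)(C)O[C@H]1CC(=O)C2=C(C)[C@H](B3OC(C)(C)C(C)(C)O3)C=C[C@@]2(C)[C@@H]1COCc1ccccc1
F3 | step 7 | (2S,3Z)-2-(benzyloxymethyl)-3-methylhex-3-en-5-yn-1-ol | C#C/C=C(C)\[C@@H](CO)COCc1ccccc1
F4 | step 17 | (3R,5S,9R,10R)-11-(2-oxo-2H-chromen-7-yloxy)-8-(trimethylsilylmethyl)-12-nordrim-6-ene-3,8-diol (C8 epimers) | C[Si](C)(C)CC1(O)C=C[C@@H]2C(C)(C)[C@H](O)CC[C@@]2(C)[C@@H]1COc1ccc2ccc(=O)oc2c1
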